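**Retrosynthetic overview**

1. The target is reached by global desilylation of a C4 ester that is made by Mitsunobu esterification with inversion at C4 (3-methylbut-2-enoic acid) from the (4R,5R,6R)-epoxy alcohol. This epoxy alcohol comes from tartrate-directed epoxidation of the ring (4R)-divinyl carbinol, so the oxirane is the second ring formed.
2. The only carbocycle, the 11-membered ring, is formed first by closing C4–C5 in a ligand-controlled Ni/Cr (Nozaki–Hiyama–Kishi) addition of a C5 alkenyl iodide to a C4 enal in an open-chain precursor.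
3. Enabling feature: C4 is a carbinol carbon flanked by the C2=C3 E-olefin, whose far end is the quaternary C1 (a γ-blocked, non-enolisable enal), and by the C5(CH3)–C6 oxirane. The hydroxy-epoxide is therefore the retron of a ring divinyl carbinol whose C5=C6 olefin is an (E)-2-metallo-2-alkene.
4. The seco iodo-enal comes from a Horner–Wadsworth–Emmons olefination (C9=C10) of a C10 aldehyde with a phosphonate that carries the (E)-alkenyl iodide (from pent-3-yn-1-ol by hydrozirconation).
5. The C10 aldehyde comes from a Johnson–Claisen rearrangement that transfers the glyceraldehyde-derived C3 carbinol centre to quaternary C1 and sets E-C2=C3. Its substrate is built from (R)-glyceraldehyde acetonide by isopropenyl Grignard addition, a first Johnson–Claisen, Weinreb ketone synthesis and CBS reduction.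

Key step: step 19

Remark: (R)-glyceraldehyde acetonide is taken as a purchasable aldehyde (otherwise made fresh from 1,2:5,6-di-O-isopropylidene-D-mannitol and NaIO4); locants used below are C1 (quaternary ring carbon), C2=C3, C4 (acyloxy), C5 and C6 (oxirane), C7, C8, C9 (CH2OH)=C10, C11, and C12–C16 for the side chain counted outward from C1.

**Route**

Step 1
Reactants: 1 (R)-2,2-dimethyl-1,3-dioxolane-4-carbaldehyde; 2 isopropenylmagnesium bromide
Product: 3 1-[(4R)-2,2-dimethyl-1,3-dioxolan-4-yl]-2-methylprop-2-en-1-ol (both carbinol epimers, carried on together)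
Conditions: THF, −78 → 0 °C; aq. NH4Cl
Reagents that add atoms: none
Why: Grignard 1,2-addition to the α-alkoxy aldehyde; the new carbinol centre need not be controlled because it is erased in step 2.

Step 2
Reactants: 3; 4 triethyl orthoacetate
Product: 6 ethyl (4E)-5-[(4S)-2,2-dimethyl-1,3-dioxolan-4-yl]-4-methylpent-4-enoate, via ketene acetal 5 (not isolated)
Conditions: EtCO2H (cat.), excess MeC(OEt)3, 140 °C, EtOH distilled off
Reagents that add atoms: none
Why: Johnson–Claisen rearrangement of a 2-methylallylic alcohol through a chair transition state with the dioxolanyl group equatorial, which should give the E trisubstituted olefin from either epimer of 3.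

Step 3
Reactants: 6
Product: 7 (4E)-5-[(4S)-2,2-dimethyl-1,3-dioxolan-4-yl]-N-methoxy-N,4-dimethylpent-4-enamide
Conditions: MeNH(OMe)·HCl, i-PrMgCl, THF, −20 °C
Reagents that add atoms: N,O-dimethylhydroxylamine hydrochloride, CNOC.Cl
Why: Weinreb amide formation by aminolysis of the ester with the chloromagnesium amide, whose chelated product should not react further at −20 °C.

Step 4
Reactants: 7; 2 isopropenylmagnesium bromide
Product: 8 (6E)-7-[(4S)-2,2-dimethyl-1,3-dioxolan-4-yl]-2,6-dimethylhepta-1,6-dien-3-one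
Conditions: THF, 0 °C; cold aq. NH4Cl
Reagents that add atoms: none
Why: Weinreb ketone synthesis; the chelated tetrahedral adduct should prevent over-addition and releases the enone only on work-up.

Step 5
Reactants: 8
Product: 9 (3R,6E)-7-[(4S)-2,2-dimethyl-1,3-dioxolan-4-yl]-2,6-dimethylhepta-1,6-dien-3-ol
Conditions: (S)-Me-CBS (0.2 equiv), catecholborane, toluene, −78 °C
Reagents that add atoms: none
Why: Corey–Bakshi–Shibata reduction; with the isopropenyl group as the large substituent the (S)-oxazaborolidine should deliver hydride to give the R carbinol (C14), and 1,2-reduction of the enone should outrun hydroboration of the olefins.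

Step 6
Reactants: 9
Product: 10 triisopropylsilyl ether of 9
Conditions: TIPSOTf, 2,6-lutidine, CH2Cl2, −78 → 0 °C
Reagents that add atoms: triisopropylsilyl trifluoromethanesulfonate, CC(C)[Si](C(C)C)(C(C)C)OS(=O)(=O)C(F)(F)F
Why: Silyl triflate silylation protects the hindered secondary allylic alcohol as an ether that should survive the later acid, hydride and Claisen steps.

Step 7
Reactants: 10
Product: 11 (2S,3E,7R)-4,8-dimethyl-7-[(triisopropylsilyl)oxy]nona-3,8-diene-1,2-diol
Conditions: PPTS (cat.), MeOH, 40 °C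
Reagents that add atoms: none
Why: Acid-catalysed transketalisation with methanol (acetonide cleavage) should free the 1,2-diol while the far more acid-stable TIPS ether stays.

Step 8
Reactants: 11
Product: 12 (2S,3E,7R)-1-[(tert-butyldimethylsilyl)oxy]-4,8-dimethyl-7-[(triisopropylsilyl)oxy]nona-3,8-dien-2-ol
Conditions: TBSCl (1.05 equiv), imidazole, CH2Cl2, 0 °C
Reagents that add atoms: tert-butyldimethylsilyl chloride, CC(C)(C)[Si](C)(C)Cl
Why: Selective silylation of the primary hydroxyl of the 1,2-diol, which should react much faster than the secondary allylic C3 hydroxyl.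

Step 9
Reactants: 12; 4 triethyl orthoacetate
Product: 14 ethyl (3R,4E)-6-[(tert-butyldimethylsilyl)oxy]-3-methyl-3-{(3R)-4-methyl-3-[(triisopropylsilyl)oxy]pent-4-en-1-yl}hex-4-enoate, via ketene acetal 13 (not isolated)
Conditions: EtCO2H (cat.), MeC(OEt)3, xylene, 140 °C, EtOH distilled off
Reagents that add atoms: none
Why: Johnson–Claisen rearrangement with 1,3-chirality transfer: in the chair transition state with CH2OTBS equatorial the new C1–C11 bond forms on the face that carried the C3–O bond, so the S carbinol and the E olefin (methyl cis to C3) should give R at quaternary C1 and the E-C2=C3 olefin.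

Step 10
Reactants: 14
Product: 15 (3R,4E)-6-[(tert-butyldimethylsilyl)oxy]-3-methyl-3-{(3R)-4-methyl-3-[(triisopropylsilyl)oxy]pent-4-en-1-yl}hex-4-enal
Conditions: DIBAL-H (1.1 equiv), CH2Cl2, −78 °C; Rochelle salt
Reagents that add atoms: none
Why: Partial reduction of the ester by DIBAL-H at −78 °C, where the aluminium hemiacetal should persist until work-up and release the aldehyde.

Step 11
Reactants: 16 pent-3-yn-1-ol
Product: 18 (3E)-4-iodopent-3-en-1-ol, via alkenylzirconocene 17 (not isolated)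
Conditions: Cp2Zr(H)Cl (2.5 equiv), THF, rt → 40 °C; then I2, 0 °C
Reagents that add atoms: iodine, II
Why: Hydrozirconation adds Zr–H syn across the alkyne, and with excess reagent the metal should settle on the less hindered methyl-bearing carbon; iodinolysis with retention then gives the E alkenyl iodide.

Step 12
Reactants: 18
Product: 19 (2E)-2,5-diiodopent-2-ene
Conditions: PPh3, I2, imidazole, CH2Cl2, 0 °C
Reagents that add atoms: iodine, II
Why: Appel-type iodination converts the primary alcohol into the iodide by SN2 displacement of the oxyphosphonium group.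

Step 13
Reactants: 19; 20 triethyl phosphonoacetate
Product: 22 ethyl (5E)-2-(diethoxyphosphoryl)-6-iodohept-5-enoate (racemic at C2), via sodium phosphonoacetate 21 (not isolated)
Conditions: NaH, THF/DMSO, 0 → 50 °C
Reagents that add atoms: none
Why: Malonate-type C-alkylation of the stabilised phosphonoacetate anion by the primary alkyl iodide (SN2), in which the alkenyl iodide should be inert.

Step 14
Reactants: 15; 22
Product: 23 ethyl (2E,5R,6E)-8-[(tert-butyldimethylsilyl)oxy]-2-[(3E)-4-iodopent-3-en-1-yl]-5-methyl-5-{(3R)-4-methyl-3-[(triisopropylsilyl)oxy]pent-4-en-1-yl}octa-2,6-dienoate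
Conditions: LiCl, DBU, MeCN, rt
Reagents that add atoms: none
Why: Horner–Wadsworth–Emmons olefination under Masamune–Roush conditions, whose reversible addition should favour the E enoate (ester trans to C11), i.e. the ring-cis C9=C10 geometry with the future CH2OH trans to C11.

Step 15
Reactants: 23
Product: 24 (2E,5R,6E)-8-[(tert-butyldimethylsilyl)oxy]-2-[(3E)-4-iodopent-3-en-1-yl]-5-methyl-5-{(3R)-4-methyl-3-[(triisopropylsilyl)oxy]pent-4-en-1-yl}octa-2,6-dien-1-ol
Conditions: DIBAL-H (2.5 equiv), CH2Cl2, −78 °C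
Reagents that add atoms: none
Why: DIBAL-H 1,2-reduction of the α,β-unsaturated ester to the allylic alcohol, which should leave the alkenyl iodide and the silyl ethers intact.

Step 16
Reactants: 24
Product: 25 1-O-tert-butyldiphenylsilyl ether of 24
Conditions: TBDPSCl, imidazole, DMF, rt
Reagents that add atoms: tert-butyl(chloro)diphenylsilane, CC(C)(C)[Si](Cl)(c1ccccc1)c1ccccc1
Why: Silylation of the primary allylic alcohol as the acid-stable TBDPS ether, which differentiates it from the C4 silyl ether.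

Step 17
Reactants: 25
Product: 26 (2E,4R,6E)-8-[(tert-butyldiphenylsilyl)oxy]-7-[(3E)-4-iodopent-3-en-1-yl]-4-methyl-4-{(3R)-4-methyl-3-[(triisopropylsilyl)oxy]pent-4-en-1-yl}octa-2,6-dien-1-ol
Conditions: PPTS (cat.), MeOH/CH2Cl2, 0 °C → rt
Reagents that add atoms: none
Why: Mild acidic methanolysis should cleave only the primary TBS ether, since primary TBDPS and secondary TIPS ethers are far more stable to acid.

Step 18
Reactants: 26
Product: 27 (2E,4R,6E)-8-[(tert-butyldiphenylsilyl)oxy]-7-[(3E)-4-iodopent-3-en-1-yl]-4-methyl-4-{(3R)-4-methyl-3-[(triisopropylsilyl)oxy]pent-4-en-1-yl}octa-2,6-dienal (seco iodo-enal)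
Conditions: MnO2, CH2Cl2, rt
Reagents that add atoms: none
Why: MnO2 oxidation is selective for the allylic alcohol and should give the E enal without touching other groups.

Step 19
Reactants: 27
Product: 29 (1R,2E,4R,5E,9E)-9-{[(tert-butyldiphenylsilyl)oxy]methyl}-1,5-dimethyl-1-{(3R)-4-methyl-3-[(triisopropylsilyl)oxy]pent-4-en-1-yl}cycloundeca-2,5,9-trien-4-ol (locants of the remark), via alkenylchromium 28 (not isolated)
Conditions: CrCl2 (4 equiv), chiral oxazoline–sulfonamide ligand (Kishi type, 4.4 equiv), Et3N, NiCl2 (10 mol%), THF, rt, 27 added by syringe pump to about 2 mM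
Reagents that add atoms: none
Why: Ni(0) inserts into the C5–I bond of 27, the alkenyl group passes to Cr(III) with retention of the E geometry (28), and this hard, aldehyde-selective nucleophile adds 1,2 to the C4 enal carbonyl (Nozaki–Hiyama–Kishi reaction; closest precedent: Ni/Cr macrocyclisations of iodoalkenyl aldehydes to 10–14-membered terpenoid carbocycles). The 11-membered ring is closed in the 11-exo-trig mode by forming C4–C5. The new C4 centre should be set as R by the chiral sulfonamide ligand on chromium, chosen to deliver the alkenyl group to the Si face of the aldehyde (catalyst control, because the remote C1 centre offers little bias). The step needs 1,2- over 1,4-addition and cyclisation over oligomerisation: the first is inherent in alkenylchromium(III) reagents and reinforced because the β-carbon C2 is neopentylic, the second should be secured by slow addition at high dilution. The enal cannot be deprotonated at the γ-position because C1 is quaternary, and the ring-cis C9=C10 olefin already present in 27 folds the chain so that C4 and C5 can meet. In one operation the step should give the complete carbocycle, the ring E-C5=C6 olefin and the allylic hydroxyl that steers the epoxidation.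

Step 20
Reactants: 29
Product: 30 (1R,2E,4R,5R,6R,9E)-9-{[(tert-butyldiphenylsilyl)oxy]methyl}-5,6-epoxy-1,5-dimethyl-1-{(3R)-4-methyl-3-[(triisopropylsilyl)oxy]pent-4-en-1-yl}cycloundeca-2,9-dien-4-ol
Conditions: Ti(OiPr)4 (20 mol%), D-(−)-DIPT (24 mol%), TBHP, 4 Å MS, CH2Cl2, −20 °C
Reagents that add atoms: tert-butyl hydroperoxide, CC(C)(C)OO
Why: Sharpless asymmetric epoxidation in its matched, kinetic-resolution mode: the D-(−)-tartrate titanium complex bound to the C4 hydroxyl should deliver oxygen to the trisubstituted C5=C6 olefin on the face that gives the erythro 4R,5R,6R epoxy alcohol, whereas the C2=C3 olefin (disubstituted, neopentylic, mismatched) and any 4S epimer should react far more slowly.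

Step 21
Reactants: 30; 31 3-methylbut-2-enoic acid
Product: 32 (1R,2E,4S,5S,6R,9E)-9-{[(tert-butyldiphenylsilyl)oxy]methyl}-5,6-epoxy-1,5-dimethyl-1-{(3R)-4-methyl-3-[(triisopropylsilyl)oxy]pent-4-en-1-yl}cycloundeca-2,9-dien-4-yl 3-methylbut-2-enoate
Conditions: PPh3, DIAD, toluene, 0 °C → rt
Reagents that add atoms: none
Why: Mitsunobu esterification: SN2 displacement of the C4 oxyphosphonium group by the carboxylate should invert C4 from R to S, turning the erythro relationship needed for the directed epoxidation into the threo relationship of the target, while SN2′ attack is blocked because C2 is neopentylic.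

Step 22
Reactants: 32
Product: 33 CNP0309478.1, (1R,2E,4S,5S,6R,9E)-5,6-epoxy-9-(hydroxymethyl)-1-[(3R)-3-hydroxy-4-methylpent-4-en-1-yl]-1,5-dimethylcycloundeca-2,9-dien-4-yl 3-methylbut-2-enoate
Conditions: TBAF, AcOH, THF, 0 °C → rt
Reagents that add atoms: none
Why: Fluoride-mediated desilylation should remove the TIPS and TBDPS ethers, and buffering with acetic acid should protect the ester and the epoxide from hydrolysis, acyl migration and Payne-type rearrangement.

**Compound list**

1 | (R)-2,2-dimethyl-1,3-dioxolane-4-carbaldehyde | O=C[C@H]1COC(C)(C)O1 | starting material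
2 | isopropenylmagnesium bromide | C=C(C)[Mg]Br | starting material
3 | 1-[(4R)-2,2-dimethyl-1,3-dioxolan-4-yl]-2-methylprop-2-en-1-ol (both carbinol epimers) | C=C(C)C(O)[C@H]1COC(C)(C)O1 | intermediate
4 | triethyl orthoacetate | CCOC(C)(OCC)OCC | starting material
5 | 1-ethoxyvinyl ether of 3 (mixed ketene acetal, not isolated) | C=C(C)C(OC(=C)OCC)[C@H]1COC(C)(C)O1 | intermediate
6 | ethyl (4E)-5-[(4S)-2,2-dimethyl-1,3-dioxolan-4-yl]-4-methylpent-4-enoate | CCOC(=O)CC/C(C)=C/[C@H]1COC(C)(C)O1 | intermediate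
7 | (4E)-5-[(4S)-2,2-dimethyl-1,3-dioxolan-4-yl]-N-methoxy-N,4-dimethylpent-4-enamide | CON(C)C(=O)CC/C(C)=C/[C@H]1COC(C)(C)O1 | intermediate
8 | (6E)-7-[(4S)-2,2-dimethyl-1,3-dioxolan-4-yl]-2,6-dimethylhepta-1,6-dien-3-one | C=C(C)C(=O)CC/C(C)=C/[C@H]1COC(C)(C)O1 | intermediate
9 | (3R,6E)-7-[(4S)-2,2-dimethyl-1,3-dioxolan-4-yl]-2,6-dimethylhepta-1,6-dien-3-ol | C=C(C)[C@H](O)CC/C(C)=C/[C@H]1COC(C)(C)O1 | intermediate
10 | triisopropylsilyl ether of 9 | C=C(C)[C@H](O[Si](C(C)C)(C(C)C)C(C)C)CC/C(C)=C/[C@H]1COC(C)(C)O1 | intermediate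
11 | (2S,3E,7R)-4,8-dimethyl-7-[(triisopropylsilyl)oxy]nona-3,8-diene-1,2-diol | C=C(C)[C@H](O[Si](C(C)C)(C(C)C)C(C)C)CC/C(C)=C/[C@H](O)CO | intermediate
12 | (2S,3E,7R)-1-[(tert-butyldimethylsilyl)oxy]-4,8-dimethyl-7-[(triisopropylsilyl)oxy]nona-3,8-dien-2-ol | C=C(C)[C@H](O[Si](C(C)C)(C(C)C)C(C)C)CC/C(C)=C/[C@H](O)CO[Si](C)(C)C(C)(C)C | intermediate
13 | 1-ethoxyvinyl ether of 12 at the C2 oxygen (mixed ketene acetal, not isolated) | C=C(C)[C@H](O[Si](C(C)C)(C(C)C)C(C)C)CC/C(C)=C/[C@H](OC(=C)OCC)CO[Si](C)(C)C(C)(C)C | intermediate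
14 | ethyl (3R,4E)-6-[(tert-butyldimethylsilyl)oxy]-3-methyl-3-{(3R)-4-methyl-3-[(triisopropylsilyl)oxy]pent-4-en-1-yl}hex-4-enoate | C=C(C)[C@H](O[Si](C(C)C)(C(C)C)C(C)C)CC[C@@](CC(=O)OCC)(C)/C=C/CO[Si](C)(C)C(C)(C)C | intermediate
15 | (3R,4E)-6-[(tert-butyldimethylsilyl)oxy]-3-methyl-3-{(3R)-4-methyl-3-[(triisopropylsilyl)oxy]pent-4-en-1-yl}hex-4-enal | C=C(C)[C@H](O[Si](C(C)C)(C(C)C)C(C)C)CC[C@@](CC=O)(C)/C=C/CO[Si](C)(C)C(C)(C)C | intermediate
16 | pent-3-yn-1-ol | CC#CCCO | starting material
17 | (E)-alkenylzirconocene chloride of 16, O-zirconated (not isolated) | C/C(=C\CCO[Zr](Cl)(C1C=CC=C1)C1C=CC=C1)[Zr](Cl)(C1C=CC=C1)C1C=CC=C1 | intermediate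
18 | (3E)-4-iodopent-3-en-1-ol | C/C(I)=C\CCO | intermediate
19 | (2E)-2,5-diiodopent-2-ene | C/C(I)=C\CCI | intermediate
20 | triethyl phosphonoacetate | CCOC(=O)CP(=O)(OCC)OCC | starting material
21 | sodium salt of triethyl phosphonoacetate (not isolated) | CCOC(=O)[CH-]P(=O)(OCC)OCC.[Na+] | intermediate
22 | ethyl (5E)-2-(diethoxyphosphoryl)-6-iodohept-5-enoate (racemic at C2) | CCOC(=O)C(CC/C=C(\C)I)P(=O)(OCC)OCC | intermediate
23 | ethyl (2E,5R,6E)-8-[(tert-butyldimethylsilyl)oxy]-2-[(3E)-4-iodopent-3-en-1-yl]-5-methyl-5-{(3R)-4-methyl-3-[(triisopropylsilyl)oxy]pent-4-en-1-yl}octa-2,6-dienoate | C=C(C)[C@H](O[Si](C(C)C)(C(C)C)C(C)C)CC[C@@](C/C=C(\CC/C=C(\C)I)C(=O)OCC)(C)/C=C/CO[Si](C)(C)C(C)(C)C | intermediate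
24 | (2E,5R,6E)-8-[(tert-butyldimethylsilyl)oxy]-2-[(3E)-4-iodopent-3-en-1-yl]-5-methyl-5-{(3R)-4-methyl-3-[(triisopropylsilyl)oxy]pent-4-en-1-yl}octa-2,6-dien-1-ol | C=C(C)[C@H](O[Si](C(C)C)(C(C)C)C(C)C)CC[C@@](C/C=C(\CC/C=C(\C)I)CO)(C)/C=C/CO[Si](C)(C)C(C)(C)C | intermediate
25 | 1-O-tert-butyldiphenylsilyl ether of 24 | C=C(C)[C@H](O[Si](C(C)C)(C(C)C)C(C)C)CC[C@@](C/C=C(\CC/C=C(\C)I)CO[Si](c1ccccc1)(c1ccccc1)C(C)(C)C)(C)/C=C/CO[Si](C)(C)C(C)(C)C | intermediate
26 | (2E,4R,6E)-8-[(tert-butyldiphenylsilyl)oxy]-7-[(3E)-4-iodopent-3-en-1-yl]-4-methyl-4-{(3R)-4-methyl-3-[(triisopropylsilyl)oxy]pent-4-en-1-yl}octa-2,6-dien-1-ol | C=C(C)[C@H](O[Si](C(C)C)(C(C)C)C(C)C)CC[C@@](C/C=C(\CC/C=C(\C)I)CO[Si](c1ccccc1)(c1ccccc1)C(C)(C)C)(C)/C=C/CO | intermediate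
27 | (2E,4R,6E)-8-[(tert-butyldiphenylsilyl)oxy]-7-[(3E)-4-iodopent-3-en-1-yl]-4-methyl-4-{(3R)-4-methyl-3-[(triisopropylsilyl)oxy]pent-4-en-1-yl}octa-2,6-dienal | C=C(C)[C@H](O[Si](C(C)C)(C(C)C)C(C)C)CC[C@@](C/C=C(\CC/C=C(\C)I)CO[Si](c1ccccc1)(c1ccccc1)C(C)(C)C)(C)/C=C/C=O | intermediate
28 | alkenylchromium(III) dichloride from 27, CrCl2 in place of iodine at C5 (not isolated) | C=C(C)[C@H](O[Si](C(C)C)(C(C)C)C(C)C)CC[C@@](C/C=C(\CC/C=C(\C)[Cr](Cl)Cl)CO[Si](c1ccccc1)(c1ccccc1)C(C)(C)C)(C)/C=C/C=O | intermediate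
29 | (1R,2E,4R,5E,9E)-9-{[(tert-butyldiphenylsilyl)oxy]methyl}-1,5-dimethyl-1-{(3R)-4-methyl-3-[(triisopropylsilyl)oxy]pent-4-en-1-yl}cycloundeca-2,5,9-trien-4-ol | C=C(C)[C@H](O[Si](C(C)C)(C(C)C)C(C)C)CC[C@@]1(C)/C=C/[C@@H](O)/C(C)=C/CC/C(CO[Si](c2ccccc2)(c2ccccc2)C(C)(C)C)=C\C1 | intermediate
30 | (1R,2E,4R,5R,6R,9E)-9-{[(tert-butyldiphenylsilyl)oxy]methyl}-5,6-epoxy-1,5-dimethyl-1-{(3R)-4-methyl-3-[(triisopropylsilyl)oxy]pent-4-en-1-yl}cycloundeca-2,9-dien-4-ol | C=C(C)[C@H](O[Si](C(C)C)(C(C)C)C(C)C)CC[C@@]1(C)/C=C/[C@@H](O)[C@@]2(C)O[C@@H]2CC/C(CO[Si](c3ccccc3)(c3ccccc3)C(C)(C)C)=C\C1 | intermediate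
31 | 3-methylbut-2-enoic acid | CC(C)=CC(=O)O | starting material
32 | (4S)-3-methylbut-2-enoate of the bis-silylated epoxy diene (4S,5S,6R; C4 inverted relative to 30) | C=C(C)[C@H](O[Si](C(C)C)(C(C)C)C(C)C)CC[C@@]1(C)/C=C/[C@H](OC(=O)C=C(C)C)[C@@]2(C)O[C@@H]2CC/C(CO[Si](c3ccccc3)(c3ccccc3)C(C)(C)C)=C\C1 | intermediate
33 | CNP0309478.1 | C=C(C)[C@H](O)CC[C@@]1(C)/C=C/[C@H](OC(=O)C=C(C)C)[C@@]2(C)O[C@@H]2CC/C(CO)=C\C1 | target

**Step count and risks**

Total step count: 22. Longest linear sequence: 19 steps (steps 1–10 and 14–22).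

Steps most likely to fail:

- Step 19. The risk is competing intermolecular coupling to oligomers and incomplete control of the carbonyl face by the ligand, so that both C4 epimers form. The fallback separates ring closure from stereocontrol. It sets out from 27, which is cyclised under ligand-free CrCl2/NiCl2 conditions in DMSO–THF at high dilution to the C4-epimeric ring dienols. The mixture is oxidised with MnO2 to the cross-conjugated ring dienone F1, and F1 is reduced with (S)-Me-CBS/catecholborane, the α-methyl-branched C5 alkenyl group acting as the large substituent, to come back to the route at 29.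

- Step 21. The risk is sluggish SN2 displacement at the hindered C4 oxyphosphonium centre with a weak acid, which would lead to retention through acyloxyphosphonium species or to elimination. The fallback sets out from 30 and inverts C4 by a Mitsunobu reaction with the stronger 4-nitrobenzoic acid to the (4S)-4-nitrobenzoate F2. The aroyl group is removed with K2CO3 in MeOH at 0 °C to give the (4S)-epoxy alcohol F3, and F3 is acylated with 3-methylbut-2-enoyl chloride (pyridine, DMAP) to come back to the route at 32.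

- Step 14. The risk is insufficient E/Z control in the olefination with the α-branched phosphonate anion. The fallback replaces the phosphonate by a stabilised phosphorane. It sets out from 19, which alkylates ethyl (triphenylphosphoranylidene)acetate to the phosphonium iodide F4. Aqueous NaOH converts this into the α-substituted ylide F5, and the Wittig reaction of F5 with 15 (toluene, 90 °C) comes back to the route at 23.

Further compounds
F1 | step 19 | (1R,2E,5E,9E)-9-{[(tert-butyldiphenylsilyl)oxy]methyl}-1,5-dimethyl-1-{(3R)-4-methyl-3-[(triisopropylsilyl)oxy]pent-4-en-1-yl}cycloundeca-2,5,9-trien-4-one | C=C(C)[C@H](O[Si](C(C)C)(C(C)C)C(C)C)CC[C@@]1(C)/C=C/C(=O)/C(C)=C/CC/C(CO[Si](c2ccccc2)(c2ccccc2)C(C)(C)C)=C\C1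
F2 | step 21 | (4S)-4-nitrobenzoate of the C4-epimer of 30 (4S,5S,6R) | C=C(C)[C@H](O[Si](C(C)C)(C(C)C)C(C)C)CC[C@@]1(C)/C=C/[C@H](OC(=O)c2ccc(cc2)[N+](=O)[O-])[C@@]3(C)O[C@@H]3CC/C(CO[Si](c4ccccc4)(c4ccccc4)C(C)(C)C)=C\C1
F3 | step 21 | (4S)-epimer of epoxy alcohol 30 (4S,5R,6R) | C=C(C)[C@H](O[Si](C(C)C)(C(C)C)C(C)C)CC[C@@]1(C)/C=C/[C@H](O)[C@@]2(C)O[C@@H]2CC/C(CO[Si](c3ccccc3)(c3ccccc3)C(C)(C)C)=C\C1
F4 | step 14 | [(5E)-1-ethoxy-6-iodo-1-oxohept-5-en-2-yl]triphenylphosphonium iodide | CCOC(=O)C(CC/C=C(\C)I)[P+](c1ccccc1)(c1ccccc1)c1ccccc1.[I-]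
F5 | step 14 | ethyl (5E)-6-iodo-2-(triphenylphosphoranylidene)hept-5-enoate | CCOC(=O)C(CC/C=C(\C)I)=P(c1ccccc1)(c1ccccc1)c1ccccc1
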